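The numbers in the tables are simulated with constants of no real substance, and the scatter is random.

**Hidden constants.** The rate constants are hidden, so you reckon from a balance of Ly instead of integrating.

| flask | Aj | Ly | remark | time |
|---|---|---|---|---|
| east | 13 mM | 20 mM | run made earlier |  |
| north-east | 30 mM | 20 mM | run made earlier |  |
| south | 20 mM | 10 mM | run made earlier |  |
| flask | 20 mM | 20.0 mM |  | 6.0 h |

- east (time / h: Aj / %, Ky / %): 0.333: 31.5, 9.7; 1.00: 19.2, 1.1; 1.50: 15.0, 1.8; 2.50: 10.0, 1.8; 4.00: 10.2, 0.4; 5.00: 10.5, 1.9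
- north-east (time / h: Aj / %, Ky / %): 0.333: 50.9, 7.0; 1.00: 42.8, 0; 1.50: 42.6, 0; 2.50: 43.0, 0; 4.00: 42.0, 0.3; 5.00: 43.0, 0.1
- south (time / h: Aj / %, Ky / %): 0.417: 60.9, 4.8; 0.667: 59.1, 1.7; 1.33: 56.2, 1.1; 2.50: 55.3, 1.2; 5.00: 53.2, 0

(scatter of a reading: 1 percentage point)

* Aj at 6.0 h, in percent of the Aj charged
* Ky at 6.0 h, in percent of the Aj charged
* Qa at 6.0 h, in percent of the Aj charged
* Ym at 6.0 h, in percent of the Aj charged

- what was read earlier has a scatter of 1 percentage point, one standard deviation
- reactions considered so far: Aj + Ly -> Qa + Kj; Aj + Ly <-> Ky + Kj; Ky <-> Ul; Ly + Qa -> Ym + Kj; Ly + Ky -> Ym + Kj; 2 Ly -> Ly2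

**Ly cost.** Aj levels off in the east, north-east and south runs. Divide the Ly charged by the Aj consumed at that level, using the mean of the last readings. East reads 1.71, north-east 1.16 and south 1.09. Call this ratio the Ly cost. Each Aj consumed takes one Ly. Any excess is Ly left over, or Ly in Ym or Ly2, and these readings, of Aj and Ky, don't say which.

**Two ways.** Your flask has the Aj charge of the south run, so first carry over the south cost. That leaves 8.50% of the Aj. Second, place the flask by its ratio of Ly to Aj charged, 1.00, on a straight line between north-east and east. The cost is then 1.37, which leaves 27.2%.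

**Which cheats.** The first way cheats. The cost read higher in east than in north-east, and higher in north-east than in south, as the ratio rose. The flask's ratio is twice the south ratio. So your own reckoning stays with the second way.

**The forecast.** It gives Aj 25%, a little lower than yours, with Ky 0.8%, Qa 48% and Ym 17%. Its reading of the runs: “The Ly balance shows little second-step loss when Aj is in excess”.

**The flask.** At 6.0 h the flask holds Aj 24.3%, Ky 0.451%, Qa 61.4% and Ym 1.91%. Ly, the limiting reagent, stands at 1.5% of its charge.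

    Aj + Ly → Qa + Kj (k = 0.0550 M⁻¹ s⁻¹)
    Aj + Ly ⇌ Ky + Kj (K = 0.460, k = 0.0490 M⁻¹ s⁻¹)
    Ky ⇌ Ul (K = 15.0, k = 0.00110 s⁻¹)
    Ly + Qa → Ym + Kj (k = 0.00160 M⁻¹ s⁻¹)
    Ly + Ky → Ym + Kj (k = 0.00180 M⁻¹ s⁻¹)
    2 Ly → Ly2 (k = 0.0150 M⁻¹ s⁻¹)

**Excess Ly.** The flask's cost, counting Ly used, is 1.30. Its excess is 4.56 mM of Ly. Ly2, at two Ly each, holds 4.18 mM of that and Ym, at one Ly beyond its Aj, 0.383 mM, so Ly2 holds more of it than Ym. Now charge 12 mM of Ly instead, with the same Aj and the same time. Between south and north-east the line gives a cost of 1.13, which leaves 47.1% of the Aj. At 6.00 h that flask holds Aj 47.6%.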